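**Retrosynthetic overview**

- The route rests on the E-trisubstituted olefin C2'=C3' of the side chain (numbered from the benzylic carbon C1'). It carries a methyl group on C3' and the arylmethyl carbon C1' on C2', which is the pattern left when methyl and a metal add syn across a terminal alkyne and the metal-bearing carbon is then coupled.
- Key disconnection: the C3'–CH3 and C2'–C1' bonds, made in one three-component operation from a C2'–C16' homopropargylic alcohol, Al(CH3)3 and 2-(chloromethyl)-6-methyl-1,4-benzoquinone. The ring stays a quinone through C5' acetylation and C12' desilylation and is reduced last.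
- The homopropargylic alcohol comes from a C5'–C16' enal by catalyst-controlled propargylation (sets C5'). The enal comes from geranyl acetate by allylic oxidation, asymmetric allylation (sets C12'), silylation, cross-metathesis with 2-methylbut-2-ene, deacetylation and oxidation.
- The chloromethylquinone comes from 2,6-dimethyl-1,4-benzoquinone by reductive methylation, benzylic halogenation and oxidative demethylation.
- No ring is formed in the route; the only ring, the six-membered carbocycle, is bought as the quinone.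

Key step: step 11

Assumption: read from the SMILES, the target is 5'S,12'R with 2'E,6'E,10'E olefins. "(+)-Ipc2B(allyl)" means the allylborane made from (−)-α-pinene, as drawn in its SMILES.

**Step 1**
Reactants: 1 geranyl acetate
Product: 3 (2E,6E)-3,7-dimethyl-8-oxoocta-2,6-dien-1-yl acetate, via allylic alcohol 2 (not isolated)
Conditions: SeO2 (cat.), t-BuOOH, salicylic acid (cat.), CH2Cl2, rt; crude mixture, MnO2, CH2Cl2, rt
Reagents that add atoms: selenium dioxide, O=[Se]=O (oxygen carrier); tert-butyl hydroperoxide, CC(C)(C)OO (terminal oxidant)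
Why: Riley allylic oxidation (ene reaction then [2,3]-sigmatropic shift) should attack the E-methyl group of the terminal trisubstituted olefin, which is more electron-rich than the olefin next to the acetate, and MnO2 should bring the alcohol/aldehyde mixture to the single E-enal; no stereocentre is formed.

**Step 2**
Reactants: 3 (2E,6E)-3,7-dimethyl-8-oxoocta-2,6-dien-1-yl acetate
Product: 5 (2E,6E,8R)-8-hydroxy-3,7-dimethylundeca-2,6,10-trien-1-yl acetate, via borinate ester 4 (not isolated)
Conditions: (+)-Ipc2B(allyl) (1 M in pentane), Et2O, −78 °C; then HOCH2CH2NH2, rt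
Reagents that add atoms: (+)-B-allyldiisopinocampheylborane, C=CCB([C@H]1C[C@H]2C[C@@H]([C@@H]1C)C2(C)C)[C@H]1C[C@H]2C[C@@H]([C@@H]1C)C2(C)C
Why: Brown allylboration through a chair-like six-membered transition state, in which the isopinocampheyl groups derived from (−)-α-pinene should deliver the allyl group to the Re face of the enal and so set the carbinol (C12' of the target) as R, while the acetate does not react at −78 °C.

**Step 3**
Reactants: 5 (2E,6E,8R)-8-hydroxy-3,7-dimethylundeca-2,6,10-trien-1-yl acetate
Product: 6 (2E,6E,8R)-8-(tert-butyldimethylsilyloxy)-3,7-dimethylundeca-2,6,10-trien-1-yl acetate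
Conditions: TBSCl, imidazole, DMF, rt
Reagents that add atoms: tert-butyldimethylsilyl chloride, CC(C)(C)[Si](C)(C)Cl
Why: Standard silylation of a secondary allylic alcohol via the silylimidazolium species; the C–O bond is not broken, so the configuration is kept.

**Step 4**
Reactants: 6 (2E,6E,8R)-8-(tert-butyldimethylsilyloxy)-3,7-dimethylundeca-2,6,10-trien-1-yl acetate; 7 2-methylbut-2-ene
Product: 8 (2E,6E,8R)-8-(tert-butyldimethylsilyloxy)-3,7,11-trimethyldodeca-2,6,10-trien-1-yl acetate
Conditions: second-generation Grubbs catalyst (H2IMes)(PCy3)Cl2Ru=CHPh (5 mol%), 2-methylbut-2-ene (large excess), CH2Cl2, 35 °C, sealed vessel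
Reagents that add atoms: none
Why: Olefin cross-metathesis in which only the monosubstituted terminal olefin should engage the ruthenium carbene, the two trisubstituted olefins of the chain stay out, and the excess of 2-methylbut-2-ene should drive the terminus to the isopropylidene group, which has no geometry to control.

**Step 5**
Reactants: 8 (2E,6E,8R)-8-(tert-butyldimethylsilyloxy)-3,7,11-trimethyldodeca-2,6,10-trien-1-yl acetate
Product: 9 (2E,6E,8R)-8-(tert-butyldimethylsilyloxy)-3,7,11-trimethyldodeca-2,6,10-trien-1-ol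
Conditions: K2CO3 (cat.), MeOH, 0 °C to rt
Reagents that add atoms: none
Why: Base-catalysed transesterification of a primary acetate with methanol; the silyl ether is stable to these conditions.

**Step 6**
Reactants: 9 (2E,6E,8R)-8-(tert-butyldimethylsilyloxy)-3,7,11-trimethyldodeca-2,6,10-trien-1-ol
Product: 10 (2E,6E,8R)-8-(tert-butyldimethylsilyloxy)-3,7,11-trimethyldodeca-2,6,10-trienal
Conditions: MnO2 (excess), CH2Cl2, rt
Reagents that add atoms: none
Why: MnO2 oxidation is selective for the primary allylic alcohol and should give the enal with the 2E geometry kept and the silyl ether untouched.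

**Step 7**
Reactants: 10 (2E,6E,8R)-8-(tert-butyldimethylsilyloxy)-3,7,11-trimethyldodeca-2,6,10-trienal; 11 allenylboronic acid pinacol ester
Product: 13 (4S,5E,9E,11R)-11-(tert-butyldimethylsilyloxy)-6,10,14-trimethylpentadeca-5,9,13-trien-1-yn-4-ol, via borate ester 12 (not isolated)
Conditions: (S)-3,3'-bis(2,4,6-triisopropylphenyl)-1,1'-binaphthyl-2,2'-diyl hydrogen phosphate (10 mol%), 4 Å molecular sieves, toluene, −20 °C; aqueous NaHCO3 work-up
Reagents that add atoms: none
Why: Chiral phosphoric acid catalysed propargylation by an allenylboronate (SE2' transfer through a closed six-membered transition state in which the acid binds a boronate oxygen and the formyl hydrogen), where the (S)-acid is expected to expose the Si face of the enal and so set C5' as S under catalyst control, the distant C12' centre having no say.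

**Step 8**
Reactants: 14 2,6-dimethyl-1,4-benzoquinone
Product: 16 2,5-dimethoxy-1,3-dimethylbenzene, via hydroquinone 15 (not isolated)
Conditions: Na2S2O4, THF/H2O, rt; then KOH, (CH3)2SO4, Bu4NBr, rt, under N2
Reagents that add atoms: dimethyl sulfate, COS(=O)(=O)OC
Why: Dithionite reduction of the quinone followed in the same flask by phase-transfer Williamson O-methylation of both phenoxides is a standard reductive methylation.

**Step 9**
Reactants: 16 2,5-dimethoxy-1,3-dimethylbenzene
Product: 18 1-(chloromethyl)-2,5-dimethoxy-3-methylbenzene, via benzylic bromide 17 (not isolated)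
Conditions: N-bromosuccinimide (0.95 equiv), azobisisobutyronitrile (cat.), PhCF3, 80 °C; filter, concentrate; LiCl (5 equiv), DMF, rt
Reagents that add atoms: N-bromosuccinimide, O=C1CCC(=O)N1Br (bromine of 17 only); lithium chloride, [Li+].[Cl-] (chlorine of 18)
Why: Wohl–Ziegler radical bromination in a non-polar solvent with initiator should take one of the two equivalent benzylic methyl groups (a slight deficit of N-bromosuccinimide limiting double bromination), and Finkelstein-type SN2 exchange with excess chloride then gives the more stable benzylic chloride.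

**Step 10**
Reactants: 18 1-(chloromethyl)-2,5-dimethoxy-3-methylbenzene
Product: 19 2-(chloromethyl)-6-methyl-1,4-benzoquinone
Conditions: (NH4)2Ce(NO3)6 (2.5 equiv), MeCN/H2O, 0 °C
Reagents that add atoms: water, O (both quinone oxygens)
Why: Oxidative demethylation of a hydroquinone dimethyl ether by tetravalent cerium (two one-electron oxidations, water adding at the oxygen-bearing ring carbons and methanol leaving) gives the quinone, and the benzylic chloride should survive the short, cold reaction.

**Step 11**
Reactants: 13 (4S,5E,9E,11R)-11-(tert-butyldimethylsilyloxy)-6,10,14-trimethylpentadeca-5,9,13-trien-1-yn-4-ol; 20 trimethylaluminium; 19 2-(chloromethyl)-6-methyl-1,4-benzoquinone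
Product: 23 2-[(2E,5S,6E,10E,12R)-12-(tert-butyldimethylsilyloxy)-5-hydroxy-3,7,11,15-tetramethylhexadeca-2,6,10,14-tetraen-1-yl]-6-methyl-1,4-benzoquinone, via alkenylalane 21 (not isolated), via aluminium alkoxide 22 (not isolated)
Conditions: Al(CH3)3 (3 equiv), Cp2ZrCl2 (0.25 equiv), ClCH2CH2Cl, 0 °C to rt; volatiles and excess Al(CH3)3 removed in vacuo, THF; 19, NiCl2(PPh3)2 (5 mol%)/n-BuLi (10 mol%), −20 to 0 °C; aqueous KNaC4H4O6 work-up
Reagents that add atoms: none
Why: One equivalent of Al(CH3)3 turns the C5' hydroxyl into its dimethylaluminium alkoxide with loss of methane, and tetravalent zirconium (Cp2ZrCl2) then activates a second equivalent for syn methylalumination of the terminal alkyne (zirconium-catalysed Negishi carboalumination), methyl going to the internal carbon C3' and aluminium to C2' to give alkenylalane 21. Oxidative addition of the benzylic-type C–Cl bond of 19 to zerovalent nickel (from NiCl2(PPh3)2 and n-BuLi), transfer of the alkenyl group from aluminium and reductive elimination then join C2' to C1' with retention at the alkenyl carbon, so the 2'E geometry follows from the syn addition. The closest known reaction type is carboalumination of a terminal alkyne followed by nickel-catalysed coupling of the alkenylalane with a chloromethylquinone, as used to attach polyprenyl chains to quinones. No ring is closed and no stereocentre is created; the two new skeletal bonds are C3'–CH3 and C2'–C1'. The step needs regioselective syn addition and a stereoretentive coupling: the terminal alkyne fixes the regiochemistry, the three trisubstituted olefins are inert to the zirconium/aluminium reagent, and holding the alane at or below room temperature guards against alkoxide-assisted E/Z isomerisation. Excess Al(CH3)3 is stripped off before 19 is added so that the quinone carbonyls are not methylated, and coupling at the quinone oxidation level makes phenol protection unnecessary.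

**Step 12**
Reactants: 23 2-[(2E,5S,6E,10E,12R)-12-(tert-butyldimethylsilyloxy)-5-hydroxy-3,7,11,15-tetramethylhexadeca-2,6,10,14-tetraen-1-yl]-6-methyl-1,4-benzoquinone
Product: 24 (2E,5S,6E,10E,12R)-12-(tert-butyldimethylsilyloxy)-3,7,11,15-tetramethyl-1-(5-methyl-3,6-dioxocyclohexa-1,4-dien-1-yl)hexadeca-2,6,10,14-tetraen-5-yl acetate
Conditions: Ac2O, pyridine, 4-(dimethylamino)pyridine (cat.), CH2Cl2, 0 °C
Reagents that add atoms: acetic anhydride, CC(=O)OC(C)=O
Why: Nucleophile-catalysed acylation of the only free hydroxyl (C5'), with C12' blocked as its silyl ether and the ring oxygens masked as the quinone; the C5'–O bond is not broken, so the S configuration is kept.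

**Step 13**
Reactants: 24 (2E,5S,6E,10E,12R)-12-(tert-butyldimethylsilyloxy)-3,7,11,15-tetramethyl-1-(5-methyl-3,6-dioxocyclohexa-1,4-dien-1-yl)hexadeca-2,6,10,14-tetraen-5-yl acetate
Product: 25 (2E,5S,6E,10E,12R)-12-hydroxy-3,7,11,15-tetramethyl-1-(5-methyl-3,6-dioxocyclohexa-1,4-dien-1-yl)hexadeca-2,6,10,14-tetraen-5-yl acetate
Conditions: HF·pyridine, pyridine, THF, 0 °C to rt
Reagents that add atoms: none
Why: Fluoride-mediated desilylation under buffered, weakly acidic conditions cleaves the Si–O bond only, so the C12' configuration, the allylic acetate and the base-sensitive quinone should all be preserved.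

**Step 14**
Reactants: 25 (2E,5S,6E,10E,12R)-12-hydroxy-3,7,11,15-tetramethyl-1-(5-methyl-3,6-dioxocyclohexa-1,4-dien-1-yl)hexadeca-2,6,10,14-tetraen-5-yl acetate
Product: 26 (2E,5S,6E,10E,12R)-1-(2,5-dihydroxy-3-methylphenyl)-12-hydroxy-3,7,11,15-tetramethylhexadeca-2,6,10,14-tetraen-5-yl acetate
Conditions: Na2S2O4, EtOAc/H2O, rt, under argon
Reagents that add atoms: none
Why: Two-phase dithionite reduction converts the quinone into the hydroquinone without touching the ester, the olefins or the stereocentres, and is placed last because the product is air-sensitive.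

**Compound list**

1 | geranyl acetate, (2E)-3,7-dimethylocta-2,6-dien-1-yl acetate | CC(C)=CCC/C(C)=C/COC(C)=O | starting material
2 | (2E,6E)-8-hydroxy-3,7-dimethylocta-2,6-dien-1-yl acetate | CC(=O)OC/C=C(\C)CC/C=C(\C)CO | intermediate
3 | (2E,6E)-3,7-dimethyl-8-oxoocta-2,6-dien-1-yl acetate | CC(=O)OC/C=C(\C)CC/C=C(\C)C=O | intermediate
4 | diisopinocampheylborinate ester of 5 (O–B(Ipc)2 on C8) | CC(=O)OC/C=C(\C)CC/C=C(\C)[C@H](OB([C@H]1C[C@H]2C[C@@H]([C@@H]1C)C2(C)C)[C@H]1C[C@H]2C[C@@H]([C@@H]1C)C2(C)C)CC=C | intermediate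
5 | (2E,6E,8R)-8-hydroxy-3,7-dimethylundeca-2,6,10-trien-1-yl acetate | CC(=O)OC/C=C(\C)CC/C=C(\C)[C@H](O)CC=C | intermediate
6 | (2E,6E,8R)-8-(tert-butyldimethylsilyloxy)-3,7-dimethylundeca-2,6,10-trien-1-yl acetate | CC(=O)OC/C=C(\C)CC/C=C(\C)[C@H](O[Si](C)(C)C(C)(C)C)CC=C | intermediate
7 | 2-methylbut-2-ene | CC=C(C)C | starting material
8 | (2E,6E,8R)-8-(tert-butyldimethylsilyloxy)-3,7,11-trimethyldodeca-2,6,10-trien-1-yl acetate | CC(=O)OC/C=C(\C)CC/C=C(\C)[C@H](O[Si](C)(C)C(C)(C)C)CC=C(C)C | intermediate
9 | (2E,6E,8R)-8-(tert-butyldimethylsilyloxy)-3,7,11-trimethyldodeca-2,6,10-trien-1-ol | OC/C=C(\C)CC/C=C(\C)[C@H](O[Si](C)(C)C(C)(C)C)CC=C(C)C | intermediate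
10 | (2E,6E,8R)-8-(tert-butyldimethylsilyloxy)-3,7,11-trimethyldodeca-2,6,10-trienal (C5'–C16' enal) | O=C/C=C(\C)CC/C=C(\C)[C@H](O[Si](C)(C)C(C)(C)C)CC=C(C)C | intermediate
11 | allenylboronic acid pinacol ester | C=C=CB1OC(C)(C)C(C)(C)O1 | starting material
12 | pinacol borate ester of 13 (O–Bpin on C5') | CC1(C)OB(O[C@H](/C=C(\C)CC/C=C(\C)[C@H](O[Si](C)(C)C(C)(C)C)CC=C(C)C)CC#C)OC1(C)C | intermediate
13 | (4S,5E,9E,11R)-11-(tert-butyldimethylsilyloxy)-6,10,14-trimethylpentadeca-5,9,13-trien-1-yn-4-ol (C2'–C16' homopropargylic alcohol) | O[C@H](/C=C(\C)CC/C=C(\C)[C@H](O[Si](C)(C)C(C)(C)C)CC=C(C)C)CC#C | intermediate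
14 | 2,6-dimethyl-1,4-benzoquinone | CC1=CC(=O)C=C(C)C1=O | starting material
15 | 2,6-dimethylbenzene-1,4-diol | Cc1cc(O)cc(C)c1O | intermediate
16 | 2,5-dimethoxy-1,3-dimethylbenzene | Cc1cc(OC)cc(C)c1OC | intermediate
17 | 1-(bromomethyl)-2,5-dimethoxy-3-methylbenzene | BrCc1cc(OC)cc(C)c1OC | intermediate
18 | 1-(chloromethyl)-2,5-dimethoxy-3-methylbenzene | ClCc1cc(OC)cc(C)c1OC | intermediate
19 | 2-(chloromethyl)-6-methyl-1,4-benzoquinone | ClCC1=CC(=O)C=C(C)C1=O | intermediate
20 | trimethylaluminium | C[Al](C)C | starting material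
21 | alkenylalane: (2'E)-C2' dimethylalanyl olefin from 13 with the C5' oxygen as its dimethylaluminium alkoxide | C[Al](C)O[C@H](/C=C(\C)CC/C=C(\C)[C@H](O[Si](C)(C)C(C)(C)C)CC=C(C)C)C/C(C)=C/[Al](C)C | intermediate
22 | dimethylaluminium C5' alkoxide of 23 | C[Al](C)O[C@H](/C=C(\C)CC/C=C(\C)[C@H](O[Si](C)(C)C(C)(C)C)CC=C(C)C)C/C(C)=C/CC1=CC(=O)C=C(C)C1=O | intermediate
23 | 2-[(2E,5S,6E,10E,12R)-12-(tert-butyldimethylsilyloxy)-5-hydroxy-3,7,11,15-tetramethylhexadeca-2,6,10,14-tetraen-1-yl]-6-methyl-1,4-benzoquinone | O[C@H](/C=C(\C)CC/C=C(\C)[C@H](O[Si](C)(C)C(C)(C)C)CC=C(C)C)C/C(C)=C/CC1=CC(=O)C=C(C)C1=O | intermediate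
24 | (2E,5S,6E,10E,12R)-12-(tert-butyldimethylsilyloxy)-3,7,11,15-tetramethyl-1-(5-methyl-3,6-dioxocyclohexa-1,4-dien-1-yl)hexadeca-2,6,10,14-tetraen-5-yl acetate | CC(=O)O[C@H](/C=C(\C)CC/C=C(\C)[C@H](O[Si](C)(C)C(C)(C)C)CC=C(C)C)C/C(C)=C/CC1=CC(=O)C=C(C)C1=O | intermediate
25 | (2E,5S,6E,10E,12R)-12-hydroxy-3,7,11,15-tetramethyl-1-(5-methyl-3,6-dioxocyclohexa-1,4-dien-1-yl)hexadeca-2,6,10,14-tetraen-5-yl acetate | CC(=O)O[C@H](/C=C(\C)CC/C=C(\C)[C@H](O)CC=C(C)C)C/C(C)=C/CC1=CC(=O)C=C(C)C1=O | intermediate
26 | (2E,5S,6E,10E,12R)-1-(2,5-dihydroxy-3-methylphenyl)-12-hydroxy-3,7,11,15-tetramethylhexadeca-2,6,10,14-tetraen-5-yl acetate | CC(=O)O[C@H](/C=C(\C)CC/C=C(\C)[C@H](O)CC=C(C)C)C/C(C)=C/Cc1cc(O)cc(C)c1O | target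

**Step count and risk**

Total step count: 14. Longest linear sequence: 11 steps (steps 1–7, then 11–14); the quinone branch (steps 8–10) joins at step 11.

The three steps most likely to fail:

Step 11. The organoaluminium species may add to the carbonyl groups or to the two unsubstituted ring positions of the quinone, or reduce it by electron transfer. Nickel may promote conjugate addition in place of insertion into the C–Cl bond. The carbometalation may stall on the aluminium alkoxide. The fallback reverses the polarity of the coupling and keeps the arene protected; it sets out from 13 and 18 and comes back at 23. Alkenylalane 21 is made from 13 as in step 11 and quenched with iodine at −30 °C to give (1E,4S,5E,9E,11R)-11-(tert-butyldimethylsilyloxy)-1-iodo-2,6,10,14-tetramethylpentadeca-1,5,9,13-tetraen-4-ol F1. Zinc insertion into 18 (Zn dust, LiCl, THF) gives (2,5-dimethoxy-3-methylbenzyl)zinc chloride F2. Negishi coupling of F1 with an excess of F2 under Pd(PPh3)4 (zerovalent palladium) in THF gives (2E,5S,6E,10E,12R)-12-(tert-butyldimethylsilyloxy)-1-(2,5-dimethoxy-3-methylphenyl)-3,7,11,15-tetramethylhexadeca-2,6,10,14-tetraen-5-ol F3. Oxidative demethylation with (NH4)2Ce(NO3)6 in MeCN/H2O at 0 °C then gives 23.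

Step 7. Facial selectivity may be poor on this β,β-disubstituted enal, turnover of the acid catalyst may be slow, and some allenyl carbinol may form through loss of SE2' regiocontrol. The fallback gives up catalyst control for resolution; it sets out from 10 and comes back at 13. Barbier addition of propargyl bromide and Zn dust in THF/aqueous NH4Cl gives the C4-epimeric mixture of (5E,9E,11R)-11-(tert-butyldimethylsilyloxy)-6,10,14-trimethylpentadeca-5,9,13-trien-1-yn-4-ol F4. Lipase-catalysed acylation (immobilised Candida antarctica lipase B, vinyl acetate, hexane) is expected, by the usual empirical preference of lipases for secondary alcohols, to acylate the 4R epimer to (4R,5E,9E,11R)-11-(tert-butyldimethylsilyloxy)-6,10,14-trimethylpentadeca-5,9,13-trien-1-yn-4-yl acetate F5. The unreacted 4S alcohol, which is 13, is separated by chromatography.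

Step 9. Bromination of the electron-rich ring or of both methyl groups may compete with mono-bromination of one methyl group. The fallback halogenates a ring-deactivated ester instead; it sets out from 14 and comes back at 18. Reductive acetylation (Zn dust, Ac2O, NaOAc, 80 °C) gives 2,6-dimethyl-1,4-phenylene diacetate F6, on which N-bromosuccinimide/azobisisobutyronitrile can only attack a methyl group, giving 2-(bromomethyl)-6-methyl-1,4-phenylene diacetate F7. KOAc in DMF gives 2-(acetoxymethyl)-6-methyl-1,4-phenylene diacetate F8. LiAlH4 in THF at 0 °C removes all three acetyl groups to give 2-(hydroxymethyl)-6-methylbenzene-1,4-diol F9. (CH3)2SO4/K2CO3 in acetone methylates the two phenols only, giving (2,5-dimethoxy-3-methylphenyl)methanol F10. SOCl2 in CH2Cl2 at 0 °C then gives 18.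

**Further compounds**

F1 | step 11 | (1E,4S,5E,9E,11R)-11-(tert-butyldimethylsilyloxy)-1-iodo-2,6,10,14-tetramethylpentadeca-1,5,9,13-tetraen-4-ol | O[C@H](/C=C(\C)CC/C=C(\C)[C@H](O[Si](C)(C)C(C)(C)C)CC=C(C)C)C/C(C)=C/I
F2 | step 11 | (2,5-dimethoxy-3-methylbenzyl)zinc chloride | Cl[Zn]Cc1cc(OC)cc(C)c1OC
F3 | step 11 | (2E,5S,6E,10E,12R)-12-(tert-butyldimethylsilyloxy)-1-(2,5-dimethoxy-3-methylphenyl)-3,7,11,15-tetramethylhexadeca-2,6,10,14-tetraen-5-ol | O[C@H](/C=C(\C)CC/C=C(\C)[C@H](O[Si](C)(C)C(C)(C)C)CC=C(C)C)C/C(C)=C/Cc1cc(OC)cc(C)c1OC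
F4 | step 7 | (5E,9E,11R)-11-(tert-butyldimethylsilyloxy)-6,10,14-trimethylpentadeca-5,9,13-trien-1-yn-4-ol, mixture of C4 epimers | OC(/C=C(\C)CC/C=C(\C)[C@H](O[Si](C)(C)C(C)(C)C)CC=C(C)C)CC#C
F5 | step 7 | (4R,5E,9E,11R)-11-(tert-butyldimethylsilyloxy)-6,10,14-trimethylpentadeca-5,9,13-trien-1-yn-4-yl acetate | CC(=O)O[C@@H](/C=C(\C)CC/C=C(\C)[C@H](O[Si](C)(C)C(C)(C)C)CC=C(C)C)CC#C
F6 | step 9 | 2,6-dimethyl-1,4-phenylene diacetate | CC(=O)Oc1cc(C)c(OC(C)=O)c(C)c1
F7 | step 9 | 2-(bromomethyl)-6-methyl-1,4-phenylene diacetate | CC(=O)Oc1cc(C)c(OC(C)=O)c(CBr)c1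
F8 | step 9 | 2-(acetoxymethyl)-6-methyl-1,4-phenylene diacetate | CC(=O)OCc1cc(OC(C)=O)cc(C)c1OC(C)=O
F9 | step 9 | 2-(hydroxymethyl)-6-methylbenzene-1,4-diol | OCc1cc(O)cc(C)c1O
F10 | step 9 | (2,5-dimethoxy-3-methylphenyl)methanol | OCc1cc(OC)cc(C)c1OC
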